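**Plan**

1. Numbering: the terpene half is numbered as a cadinane (C1 ring-fusion CH, C2 and C3 CH2, C4 spiro carbon bearing the chroman oxygen, C5=C6 alkene, C7 CH–iPr, C10 CH–Me); C1′ is the CHPh carbon of the chroman.
2. Retrosynthetic cuts, in order: the two aryl–CHO bonds; C5=C6 of ring B (metathesis); O–C4 of the chroman ring (Pd allylic etherification); C3–C4 (B-alkyl Suzuki coupling); C1–C2 (aldol on menthone); C1′–phenyl (Rh conjugate addition to a coumarin).
3. Enabling feature: C5=C6 is the only alkene and lies in ring B between the spiro carbon C4 and C6 of ring A. Cutting it leaves a vinyl group on C4 of a complete chroman and an exocyclic methylene on C6 of a complete menthane ring, held 1,6 to each other by the C3–C2–C1 chain on a quaternary centre.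
4. Forward order: coumarin → aryl-substituted (Z)-vinyl iodide; menthone → 2-(methylenecyclohexyl)ethyl iodide; Suzuki union at C3–C4; chroman ring by O–C4 closure; ring B by metathesis; fluoride deprotection; double formylation.
5. Stereochemistry: C7 and C10 from (−)-menthone; C1 by hydrogenation of the 2-alkylidene ketone anti to the axial C10 methyl; C1′ by Rh/(R)-SEGPHOS; C4 by Pd/Trost ligand acting on a geometrically pure (E)-allyl carbonate.
6. Protecting groups: the two spectator phenols are SEM ethers, freed by fluoride before formylation, because the tertiary allylic C4–O bond would not survive the acids needed to cleave methyl ethers.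

Key step: step 18

Assumption: the ligand enantiomer in step 17 controls which C4 epimer of 27 predominates, by analogy with the recalled (not verified) behaviour of (E)-configured trisubstituted phenol allyl carbonates.
Convention: numbered building blocks stand under Reactants; the line "Reagents that add atoms" lists only unnumbered reagents. SEM = 2-(trimethylsilyl)ethoxymethyl, TIPS = triisopropylsilyl, TBS = tert-butyldimethylsilyl.

**Route**

Step 1
Reactants: 1 5,7-dihydroxycoumarin
Product: 2 5,7-bis(SEM-oxy)coumarin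
Conditions: SEMCl (2.5 equiv), i-Pr2NEt, DMF, 0 °C → rt
Reagents that add atoms: 2-(trimethylsilyl)ethoxymethyl chloride, C[Si](C)(C)CCOCCl
Why: O-alkylation of both phenols with the reactive α-chloro ether (Williamson-type etherification) installs groups that are later removed by fluoride instead of acid.

Step 2
Reactants: 2 5,7-bis(SEM-oxy)coumarin; 3 phenylboronic acid
Product: 4 (4R)-4-phenyl-5,7-bis(SEM-oxy)chroman-2-one
Conditions: Rh(acac)(C2H4)2 (3 mol%), (R)-SEGPHOS, PhB(OH)2 (5 equiv), dioxane/H2O 10:1, 60 °C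
Reagents that add atoms: none
Why: Hayashi–Miyaura Rh-catalysed asymmetric 1,4-addition of an arylboronic acid to a coumarin, in which the phenyl–Rh(I)/(R)-SEGPHOS complex inserts the C3=C4 bond on one enantioface and should set C1′ as R by analogy with simpler coumarins.

Step 3
Reactants: 4 (4R)-4-phenyl-5,7-bis(SEM-oxy)chroman-2-one
Product: 5 (4R)-4-phenyl-5,7-bis(SEM-oxy)chroman-2-ol (lactol, both anomers)
Conditions: DIBAL-H (1.1 equiv), toluene, −78 °C; Rochelle salt
Reagents that add atoms: none
Why: DIBAL-H reduction of the aryl lactone stops at the tetrahedral aluminium hemiacetal at −78 °C and gives the lactol on work-up, C1′ not being enolisable.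

Step 4
Reactants: 5 (4R)-4-phenyl-5,7-bis(SEM-oxy)chroman-2-ol
Product: 6 2-[(1R)-1-phenylbut-3-yn-1-yl]-3,5-bis(SEM-oxy)phenol
Conditions: dimethyl (1-diazo-2-oxopropyl)phosphonate, K2CO3, MeOH, 0 °C → rt
Reagents that add atoms: dimethyl (1-diazo-2-oxopropyl)phosphonate, CC(=O)C(=[N+]=[N-])P(=O)(OC)OC
Why: Seyferth–Gilbert homologation in the Ohira–Bestmann variant acts on the hydroxy aldehyde in equilibrium with the lactol, turning the lactol carbon into C4 and adding C5 as the alkyne terminus.

Step 5
Reactants: 6 2-[(1R)-1-phenylbut-3-yn-1-yl]-3,5-bis(SEM-oxy)phenol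
Product: 7 triisopropylsilyl ether of 6
Conditions: TIPSCl, imidazole, DMF, rt
Reagents that add atoms: triisopropylsilyl chloride, CC(C)[Si](Cl)(C(C)C)C(C)C
Why: Imidazole-promoted silylation masks the only acidic O–H before the acetylide chemistry and keeps this oxygen distinguishable, since aryl TIPS ethers fall to buffered fluoride at 0 °C whereas aryl SEM ethers need hot fluoride.

Step 6
Reactants: 7 triisopropylsilyl ether of 6
Product: 9 (5R)-5-phenyl-5-[2-(TIPS-oxy)-4,6-bis(SEM-oxy)phenyl]pent-2-yn-1-ol, via lithium acetylide 8 (not isolated)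
Conditions: n-BuLi (1.05 equiv), THF, −78 °C; (CH2O)n, −78 °C → rt; H2O
Reagents that add atoms: formaldehyde (as paraformaldehyde), C=O
Why: Deprotonation of the terminal alkyne, far more acidic than C1′–H, and addition of the lithium acetylide to formaldehyde (acetylide hydroxymethylation) give the propargylic alcohol.

Step 7
Reactants: 9 (5R)-5-phenyl-5-[2-(TIPS-oxy)-4,6-bis(SEM-oxy)phenyl]pent-2-yn-1-ol
Product: 11 (2Z,5R)-3-iodo-5-phenyl-5-[2-(TIPS-oxy)-4,6-bis(SEM-oxy)phenyl]pent-2-en-1-ol, via vinylalanate 10 (not isolated)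
Conditions: Red-Al, THF, 0 °C → rt; EtOAc; I2, −78 °C → 0 °C
Reagents that add atoms: iodine, II
Why: Hydroxyl-directed anti-hydroalumination of the propargylic alcohol places aluminium on the distal carbon C4 in a five-membered alanate, and iodinolysis with retention gives only the (Z)-3-iodoallylic alcohol with iodine cis to CH2OH.

Step 8
Reactants: 12 (−)-menthone; 13 (tert-butyldimethylsilyloxy)acetaldehyde
Product: 15 (3R,6S)-2-[2-(TBS-oxy)-1-hydroxyethyl]-6-isopropyl-3-methylcyclohexanone (mixture at C2 and the carbinol carbon), via lithium enolate 14 (not isolated)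
Conditions: LDA, THF, −78 °C; 13, −78 °C; H2O
Reagents that add atoms: none
Why: LDA removes a proton from the less hindered α-methylene carbon (the future C1) under kinetic control and the enolate adds to the aldehyde at −78 °C (directed aldol addition); both new centres are erased in step 9 and C7 is untouched.

Step 9
Reactants: 15 (3R,6S)-2-[2-(TBS-oxy)-1-hydroxyethyl]-6-isopropyl-3-methylcyclohexanone
Product: 17 (2E,3R,6S)-2-[2-(TBS-oxy)ethylidene]-6-isopropyl-3-methylcyclohexanone, via mesylate 16 (not isolated)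
Conditions: MsCl, Et3N, CH2Cl2, −20 → 0 °C; DBU, 0 °C, short contact
Reagents that add atoms: none
Why: Mesylation and E1cB elimination through the C1 enolate give the conjugated (E)-alkylidene ketone with the CH2OTBS group anti to the carbonyl, and cold, brief base contact is used because the C7 epimer would be the thermodynamically favoured form of this enone.

Step 10
Reactants: 17 (2E,3R,6S)-2-[2-(TBS-oxy)ethylidene]-6-isopropyl-3-methylcyclohexanone
Product: 18 (2R,3R,6S)-2-[2-(TBS-oxy)ethyl]-6-isopropyl-3-methylcyclohexanone (side chain cis to the C3 methyl, trans to the C6 isopropyl)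
Conditions: H2 (1 atm), 5% Pd/C, EtOAc, rt
Reagents that add atoms: none
Why: Heterogeneous hydrogenation adds H2 syn to the exocyclic C1=C2 bond from the face opposite the C10 methyl, which allylic 1,3-strain with the (E)-substituent holds axial, so the side chain should end up cis to that methyl (C1 R) and any minor C1 epimer can be removed at this inexpensive stage.

Step 11
Reactants: 18 (2R,3R,6S)-2-[2-(TBS-oxy)ethyl]-6-isopropyl-3-methylcyclohexanone
Product: 19 tert-butyl{2-[(1R,3S,6R)-3-isopropyl-6-methyl-2-methylidenecyclohexyl]ethoxy}dimethylsilane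
Conditions: Zn, CH2Br2, TiCl4, THF/CH2Cl2, 0 °C → rt
Reagents that add atoms: dibromomethane, BrCBr
Why: Takai–Lombardo methylenation with the non-basic Zn/CH2Br2/TiCl4 reagent converts hindered, enolisable ketones into methylene compounds without epimerising the α-centres (here C1 and C7), as is known for menthone-type ketones.

Step 12
Reactants: 19 tert-butyl{2-[(1R,3S,6R)-3-isopropyl-6-methyl-2-methylidenecyclohexyl]ethoxy}dimethylsilane
Product: 20 2-[(1R,3S,6R)-3-isopropyl-6-methyl-2-methylidenecyclohexyl]ethanol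
Conditions: TBAF, THF, rt; H2O
Reagents that add atoms: none
Why: Fluoride-induced desilylation of the primary TBS ether, with nothing else in 19 reactive toward TBAF.

Step 13
Reactants: 20 2-[(1R,3S,6R)-3-isopropyl-6-methyl-2-methylidenecyclohexyl]ethanol
Product: 21 (1R,3S,6R)-1-(2-iodoethyl)-3-isopropyl-6-methyl-2-methylidenecyclohexane
Conditions: PPh3, imidazole, I2, CH2Cl2, 0 °C → rt
Reagents that add atoms: iodine, II
Why: Appel-type iodination converts the primary alcohol into the iodide by SN2 displacement of the alkoxyphosphonium ion, with no stereocentre involved.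

Step 14
Reactants: 21 (1R,3S,6R)-1-(2-iodoethyl)-3-isopropyl-6-methyl-2-methylidenecyclohexane; 11 (2Z,5R)-3-iodo-5-phenyl-5-[2-(TIPS-oxy)-4,6-bis(SEM-oxy)phenyl]pent-2-en-1-ol
Product: 24 (2E,5R)-3-{2-[(1R,3S,6R)-3-isopropyl-6-methyl-2-methylidenecyclohexyl]ethyl}-5-phenyl-5-[2-(TIPS-oxy)-4,6-bis(SEM-oxy)phenyl]pent-2-en-1-ol, via alkyllithium 22 (not isolated), via B-alkyl borinate 23 (not isolated)
Conditions: 21, t-BuLi (2.1 equiv), Et2O, −78 °C; 9-MeO-9-BBN, THF, −78 °C → rt; then 11, Pd(dppf)Cl2 (10 mol%), AsPh3, aq. K3PO4, DMF, rt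
Reagents that add atoms: none
Why: B-alkyl Suzuki–Miyaura coupling, in which lithium–iodine exchange and capture by 9-MeO-9-BBN give a boron ate complex that transfers its primary alkyl group to the vinyl–Pd(II) species from 11, forms C3–C4 with retention of alkene geometry and gives the (E)-trisubstituted allylic alcohol.

Step 15
Reactants: 24 (E)-allylic alcohol
Product: 25 methyl carbonate of 24
Conditions: ClCO2Me, pyridine, CH2Cl2, 0 °C
Reagents that add atoms: methyl chloroformate, COC(=O)Cl
Why: Acylation of the primary allylic alcohol installs the carbonate leaving group for Pd(0) ionisation, the phenol still being silylated so that only one oxygen reacts.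

Step 16
Reactants: 25 methyl carbonate of 24
Product: 26 methyl (2E,5R)-5-[2-hydroxy-4,6-bis(SEM-oxy)phenyl]-3-{2-[(1R,3S,6R)-3-isopropyl-6-methyl-2-methylidenecyclohexyl]ethyl}-5-phenylpent-2-en-1-yl carbonate
Conditions: TBAF, AcOH, THF, 0 °C
Reagents that add atoms: none
Why: Acetic acid-buffered fluoride removes the aryl TIPS group (desilylation) under conditions that leave aryl SEM ethers and the allylic carbonate intact, liberating the phenol nucleophile.

Step 17
Reactants: 26 phenol allyl carbonate
Product: 27 (2S,4R)-2-{2-[(1R,3S,6R)-3-isopropyl-6-methyl-2-methylidenecyclohexyl]ethyl}-4-phenyl-5,7-bis(SEM-oxy)-2-vinylchromane (C4 S, C1′ R, C1 R, C7 S, C10 R)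
Conditions: Pd2(dba)3·CHCl3 (2.5 mol%), DACH-phenyl Trost ligand (7.5 mol%, enantiomer chosen for the required C4 configuration), AcOH (1 equiv), CH2Cl2, rt
Reagents that add atoms: none
Why: Pd-catalysed asymmetric allylic alkylation with a phenol nucleophile, in which ionisation of the carbonate gives a 1,1-disubstituted π-allyl complex and the phenol attacks its substituted terminus in a 6-exo closure inside the chiral ligand pocket, so C4 is set by the catalyst on the single (E) geometry while acetic acid promotes π–σ–π equilibration.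

Step 18
Reactants: 27 2-vinylchroman tethered to the methylenecyclohexane
Product: 28 di-O-SEM spirochroman with the C5=C6 alkene (C4 S, C1′ R, C1 R, C7 S, C10 R)
Conditions: Hoveyda–Grubbs II (10 mol%), 1,4-benzoquinone (20 mol%), toluene (2 mM), 80 °C, Ar sparge
Reagents that add atoms: none
Why: Olefin metathesis by the Chauvin mechanism: the Ru alkylidene exchanges onto the monosubstituted C4 vinyl group, the resulting C5 alkylidene adds intramolecularly [2+2] to the C6 exocyclic methylene, and cycloreversion of the ruthenacyclobutane delivers the C5=C6 bond with loss of ethylene. The closest known reaction type is ring-closing metathesis of a vinyl group with a 1,1-disubstituted alkene to a trisubstituted cyclohexene using second-generation Ru–NHC catalysts. Ring B closes as a six-membered carbocycle in which both former alkene carbons become ring members, the chain C4–C3–C2–C1–C6 placing the termini 1,6. No stereocentre is created or touched: C4 and C1′ were fixed by the Pd and Rh catalysts, C1 by hydrogenation, C7 and C10 by menthone, and the neutral conditions leave the allylic C1–H alone. The step needs ring closure in preference to dimerisation at the vinyl group and no Ru–H migration of the new alkene; the quaternary C4 (gem-disubstituent effect), the strain-free six-membered product, high dilution, ethylene purge and benzoquinone as hydride scavenger should secure this.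

Step 19
Reactants: 28 di-O-SEM spirochroman
Product: 29 5,7-dihydroxy spirochroman (same configuration as 28)
Conditions: TBAF (excess), DMPU, 80 °C; then AcOH, H2O
Reagents that add atoms: none
Why: Fluoride attacks silicon of each SEM group and fragmentation releases ethylene, formaldehyde and the phenoxide (fluoride-mediated SEM cleavage), a base-side deprotection chosen because the tertiary allylic C4–O bond would ionise under acid.

Step 20
Reactants: 29 5,7-dihydroxy spirochroman
Product: 31 guajadial C, via bis-iminium salt 30 (not isolated)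
Conditions: POCl3 (6 equiv), DMF, MeCN, 0 °C → rt; then aq. NaOAc, rt
Reagents that add atoms: N,N-dimethylformamide, CN(C)C=O; water, O
Why: Vilsmeier–Haack formylation, in which the chloroiminium ion from DMF/POCl3 substitutes both free positions of the phloroglucinol-type ring (kept nucleophilic for the second substitution by the two free hydroxyls) and aqueous hydrolysis of the bis-iminium salt gives the dialdehyde.

**Compound list**

1 | 5,7-dihydroxycoumarin | O=c1ccc2c(O)cc(O)cc2o1 | starting material
2 | 5,7-bis(SEM-oxy)coumarin | O=c1ccc2c(OCOCC[Si](C)(C)C)cc(OCOCC[Si](C)(C)C)cc2o1 | intermediate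
3 | phenylboronic acid | OB(O)c1ccccc1 | starting material
4 | (4R)-4-phenyl-5,7-bis(SEM-oxy)chroman-2-one | O=C1C[C@H](c2ccccc2)c2c(OCOCC[Si](C)(C)C)cc(OCOCC[Si](C)(C)C)cc2O1 | intermediate
5 | (4R)-4-phenyl-5,7-bis(SEM-oxy)chroman-2-ol (lactol, both anomers) | OC1C[C@H](c2ccccc2)c2c(OCOCC[Si](C)(C)C)cc(OCOCC[Si](C)(C)C)cc2O1 | intermediate
6 | 2-[(1R)-1-phenylbut-3-yn-1-yl]-3,5-bis(SEM-oxy)phenol | C#CC[C@H](c1ccccc1)c1c(OCOCC[Si](C)(C)C)cc(OCOCC[Si](C)(C)C)cc1O | intermediate
7 | triisopropylsilyl ether of 6 | C#CC[C@H](c1ccccc1)c1c(OCOCC[Si](C)(C)C)cc(OCOCC[Si](C)(C)C)cc1O[Si](C(C)C)(C(C)C)C(C)C | intermediate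
8 | lithium acetylide of 7 | [Li]C#CC[C@H](c1ccccc1)c1c(OCOCC[Si](C)(C)C)cc(OCOCC[Si](C)(C)C)cc1O[Si](C(C)C)(C(C)C)C(C)C | intermediate
9 | (5R)-5-phenyl-5-[2-(TIPS-oxy)-4,6-bis(SEM-oxy)phenyl]pent-2-yn-1-ol | OCC#CC[C@H](c1ccccc1)c1c(OCOCC[Si](C)(C)C)cc(OCOCC[Si](C)(C)C)cc1O[Si](C(C)C)(C(C)C)C(C)C | intermediate
10 | sodium vinylalanate from 9 (five-membered O–Al–C=C–C ring, two 2-methoxyethoxy ligands on Al) | [Na+].COCCO[Al-]1(OCCOC)OCC=C1C[C@H](c1ccccc1)c1c(OCOCC[Si](C)(C)C)cc(OCOCC[Si](C)(C)C)cc1O[Si](C(C)C)(C(C)C)C(C)C | intermediate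
11 | (2Z,5R)-3-iodo-5-phenyl-5-[2-(TIPS-oxy)-4,6-bis(SEM-oxy)phenyl]pent-2-en-1-ol | OC/C=C(\I)C[C@H](c1ccccc1)c1c(OCOCC[Si](C)(C)C)cc(OCOCC[Si](C)(C)C)cc1O[Si](C(C)C)(C(C)C)C(C)C | intermediate
12 | (−)-menthone, (2S,5R)-2-isopropyl-5-methylcyclohexanone | CC(C)[C@@H]1CC[C@@H](C)CC1=O | starting material
13 | (tert-butyldimethylsilyloxy)acetaldehyde | O=CCO[Si](C)(C)C(C)(C)C | starting material
14 | lithium (3R,6S)-6-isopropyl-3-methylcyclohex-1-en-1-olate | CC(C)[C@@H]1CC[C@@H](C)C=C1O[Li] | intermediate
15 | (3R,6S)-2-[2-(TBS-oxy)-1-hydroxyethyl]-6-isopropyl-3-methylcyclohexanone (mixture at C2 and carbinol carbon) | CC(C)[C@@H]1CC[C@@H](C)C(C(O)CO[Si](C)(C)C(C)(C)C)C1=O | intermediate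
16 | methanesulfonate of 15 | CC(C)[C@@H]1CC[C@@H](C)C(C(CO[Si](C)(C)C(C)(C)C)OS(C)(=O)=O)C1=O | intermediate
17 | (2E,3R,6S)-2-[2-(TBS-oxy)ethylidene]-6-isopropyl-3-methylcyclohexanone | CC(C)[C@@H]1CC[C@@H](C)/C(=C\CO[Si](C)(C)C(C)(C)C)C1=O | intermediate
18 | (2R,3R,6S)-2-[2-(TBS-oxy)ethyl]-6-isopropyl-3-methylcyclohexanone | CC(C)[C@@H]1CC[C@@H](C)[C@@H](CCO[Si](C)(C)C(C)(C)C)C1=O | intermediate
19 | tert-butyl{2-[(1R,3S,6R)-3-isopropyl-6-methyl-2-methylidenecyclohexyl]ethoxy}dimethylsilane | CC(C)[C@@H]1CC[C@@H](C)[C@@H](CCO[Si](C)(C)C(C)(C)C)C1=C | intermediate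
20 | 2-[(1R,3S,6R)-3-isopropyl-6-methyl-2-methylidenecyclohexyl]ethanol | CC(C)[C@@H]1CC[C@@H](C)[C@@H](CCO)C1=C | intermediate
21 | (1R,3S,6R)-1-(2-iodoethyl)-3-isopropyl-6-methyl-2-methylidenecyclohexane | CC(C)[C@@H]1CC[C@@H](C)[C@@H](CCI)C1=C | intermediate
22 | alkyllithium from 21 | CC(C)[C@@H]1CC[C@@H](C)[C@@H](CC[Li])C1=C | intermediate
23 | lithium B-alkyl-B-methoxy-9-borabicyclo[3.3.1]nonane ate complex from 22 | [Li+].CC(C)[C@@H]1CC[C@@H](C)[C@@H](CC[B-]2(OC)C3CCCC2CCC3)C1=C | intermediate
24 | (2E,5R)-3-{2-[(1R,3S,6R)-3-isopropyl-6-methyl-2-methylidenecyclohexyl]ethyl}-5-phenyl-5-[2-(TIPS-oxy)-4,6-bis(SEM-oxy)phenyl]pent-2-en-1-ol | OC/C=C(\CC[C@@H]1[C@H](C)CC[C@@H](C(C)C)C1=C)C[C@H](c1ccccc1)c1c(OCOCC[Si](C)(C)C)cc(OCOCC[Si](C)(C)C)cc1O[Si](C(C)C)(C(C)C)C(C)C | intermediate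
25 | methyl carbonate of 24 | COC(=O)OC/C=C(\CC[C@@H]1[C@H](C)CC[C@@H](C(C)C)C1=C)C[C@H](c1ccccc1)c1c(OCOCC[Si](C)(C)C)cc(OCOCC[Si](C)(C)C)cc1O[Si](C(C)C)(C(C)C)C(C)C | intermediate
26 | free phenol of 25 (TIPS removed) | COC(=O)OC/C=C(\CC[C@@H]1[C@H](C)CC[C@@H](C(C)C)C1=C)C[C@H](c1ccccc1)c1c(OCOCC[Si](C)(C)C)cc(OCOCC[Si](C)(C)C)cc1O | intermediate
27 | (2S,4R)-2-{2-[(1R,3S,6R)-3-isopropyl-6-methyl-2-methylidenecyclohexyl]ethyl}-4-phenyl-5,7-bis(SEM-oxy)-2-vinylchromane | CC(C)[C@@H]1CC[C@@H](C)[C@@H](CC[C@@]2(C=C)C[C@H](c3ccccc3)c3c(OCOCC[Si](C)(C)C)cc(OCOCC[Si](C)(C)C)cc3O2)C1=C | intermediate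
28 | di-O-SEM spirochroman with C5=C6 alkene (C4 S, C1′ R, C1 R, C7 S, C10 R) | CC(C)[C@@H]1CC[C@@H](C)[C@H]2CC[C@@]3(C=C12)C[C@H](c1ccccc1)c1c(OCOCC[Si](C)(C)C)cc(OCOCC[Si](C)(C)C)cc1O3 | intermediate
29 | 5,7-dihydroxy spirochroman (configuration as 28) | CC(C)[C@@H]1CC[C@@H](C)[C@H]2CC[C@@]3(C=C12)C[C@H](c1ccccc1)c1c(O)cc(O)cc1O3 | intermediate
30 | 6,8-bis(N,N-dimethyliminiomethyl) dichloride of 29 | CC(C)[C@@H]1CC[C@@H](C)[C@H]2CC[C@@]3(C=C12)C[C@H](c1ccccc1)c1c(O)c(C=[N+](C)C)c(O)c(C=[N+](C)C)c1O3.[Cl-].[Cl-] | intermediate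
31 | guajadial C (C4 S, C1′ R, C1 R, C7 S, C10 R) | CC(C)[C@@H]1CC[C@@H](C)[C@H]2CC[C@@]3(C=C12)C[C@H](c1ccccc1)c1c(O)c(C=O)c(O)c(C=O)c1O3 | target

**Step count and risks**

Total step count: 20. Longest linear sequence: 14 steps (steps 1–7, then 14–20); the menthone branch (steps 8–13) joins at step 14.

Steps most likely to fail:

Step 18 (ring-closing metathesis). The catalyst may load slowly on the vinyl group next to the quaternary C4 and engage the doubly α-branched C6 methylene poorly, so that dimerisation through the vinyl groups or ruthenium hydride-induced alkene migration outruns ring closure. The fallback forms the same C5=C6 bond by carbonyl coupling. It sets out from 27: oxidative cleavage of both terminal alkenes (OsO4 cat., NaIO4, 2,6-lutidine, dioxane/H2O) should give the C4-formyl C6-ketone F1. Intramolecular McMurry coupling (TiCl3(DME)1.5, Zn–Cu, DME, reflux, slow addition) then joins C5 to C6 and returns to the route at 28.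

Step 10 (hydrogenation setting C1). Facial selectivity may be poor because the axial C7 isopropyl shields the face opposite the C10 methyl to some extent, and the strained enone may epimerise at C7 on the catalyst. The fallback replaces surface hydrogenation by enolate protonation. It sets out from 17: copper hydride-catalysed conjugate hydrosilylation ([(Ph3P)CuH]6 cat., PhMe2SiH, toluene, rt) should give the regiodefined dimethylphenylsilyl enol ether F2. Cleavage with MeLi (THF, 0 °C) to the amine-free lithium enolate and kinetic protonation at −78 °C with 2,6-di-tert-butylphenol, anti to the pseudoaxial C10 methyl, returns to the route at 18.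

Step 17 (allylic etherification setting C4). Mismatched double stereodifferentiation with C1′, or incomplete equilibration of the diastereomeric π-allyl complexes, may erode selectivity at C4. The fallback sets C4 by reagent-controlled epoxidation and invertive ring opening. It sets out from 24: Sharpless asymmetric epoxidation with D-(−)-diethyl tartrate (Ti(OiPr)4, t-BuOOH, 4 Å MS, CH2Cl2, −20 °C) should give the (2R,3R)-epoxy alcohol F3. Buffered TBAF frees the phenol to give the epoxy phenol F4. Camphorsulfonic acid (cat., CH2Cl2, 0 °C) triggers 6-exo opening at the tertiary epoxide carbon with inversion to give the chroman 1,2-diol F5. Deoxygenation of the diol to the alkene (PPh3, imidazole, I2, toluene, 80 °C) returns to the route at 27.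

Further compounds
F1 | step 18 | (2S,4R)-2-{2-[(1R,3S,4R)-3-isopropyl-4... ring ketone: 2-oxo-3-isopropyl-6-methylcyclohexyl]ethyl}-4-phenyl-5,7-bis(SEM-oxy)chromane-2-carbaldehyde (keto aldehyde from cleavage of both alkenes of 27) | CC(C)[C@@H]1CC[C@@H](C)[C@@H](CC[C@@]2(C=O)C[C@H](c3ccccc3)c3c(OCOCC[Si](C)(C)C)cc(OCOCC[Si](C)(C)C)cc3O2)C1=O
F2 | step 10 | dimethylphenylsilyl enol ether of 18 (C1=C6 enol ether, C7 and C10 as in menthone) | CC(C)[C@@H]1CC[C@@H](C)C(CCO[Si](C)(C)C(C)(C)C)=C1O[Si](C)(C)c1ccccc1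
F3 | step 17 | (2R,3R)-2,3-epoxy alcohol of 24 (epoxide across C4–C5, TIPS ether retained) | OC[C@H]1O[C@]1(CC[C@@H]2[C@H](C)CC[C@@H](C(C)C)C2=C)C[C@H](c1ccccc1)c1c(OCOCC[Si](C)(C)C)cc(OCOCC[Si](C)(C)C)cc1O[Si](C(C)C)(C(C)C)C(C)C
F4 | step 17 | free phenol of F3 | OC[C@H]1O[C@]1(CC[C@@H]2[C@H](C)CC[C@@H](C(C)C)C2=C)C[C@H](c1ccccc1)c1c(OCOCC[Si](C)(C)C)cc(OCOCC[Si](C)(C)C)cc1O
F5 | step 17 | chroman 1,2-diol: 27 with the vinyl group replaced by (1R)-1,2-dihydroxyethyl | CC(C)[C@@H]1CC[C@@H](C)[C@@H](CC[C@@]2([C@H](O)CO)C[C@H](c3ccccc3)c3c(OCOCC[Si](C)(C)C)cc(OCOCC[Si](C)(C)C)cc3O2)C1=C
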